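**Plan**

- Retrosynthesis: the CH2–CH2 link is cut between its two carbons (radical conjugate addition of a right-half primary iodide to a left-half α-methylene ketone). The left C=CH2 and the right C(OH)CH3 both go back to α-methylene ketones of one type.
- Both trans-fused 2,2,5a-trimethyl-1-benzoxepane halves have the same absolute configuration and come from one intermediate (13). Each oxepane is cut at the ring O–C(CH3)2 bond and at the bond from the quaternary ring-fusion carbon to its ring CH2, a (4+3) disconnection.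
- Enabling feature: in the 2,2-dimethyloxepan-3-one ring the C(=O)–CH2 pair is a masked alkyne, and its two neighbours (the O-bearing C(CH3)2 and the CH2 on the quaternary carbon) are both propargylic. The four-carbon unit is therefore a Co2(CO)6-complexed 1,4-dielectrophile whose bent alkyne fits a seven-membered ring. The ring oxygen and the methyl-bearing quaternary carbon sit 1,3 on the cyclohexane and map onto a β-silyloxy silyl enol ether as C,O-dinucleophile.
- Forward: cyclohexane from 2-methylcyclohexane-1,3-dione; oxepane by tandem Nicholas annulation; alkyne to cis-alkene, epoxide and carbinol; methylenation and allylic oxidation to the α-methylene ketones; divergence, union, end-game.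
- Stereochemistry: one carbinol centre is set by Corey–Bakshi–Shibata reduction. It relays to the quaternary carbon (anti alkylation) and the trans ring fusion, and from there to the epoxide face, the methyl addition, the hydroboration and the last α-centre, all by substrate control.

Key step: step 6

Remark: in the SMILES the alkyne–Co2(CO)6 unit is written as a C2Co2 tetrahedrane with carbonyl ligands as Co=C=O; 16 and 18 are carried as mixtures at the new carbinol carbon, which is oxidised in the next step.

**Route**

Step 1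
Reactants: 1 2-methylcyclohexane-1,3-dione
Product: 2 3-[(tert-butyldimethylsilyl)oxy]-2-methylcyclohex-2-en-1-one
Conditions: TBSCl, Et3N, CH2Cl2, 0 °C to rt
Reagents that add atoms: tert-butyldimethylsilyl chloride, CC(C)(C)[Si](C)(C)Cl
Why: O-silylation of the enol form of the cyclic 1,3-dione (silyl enol ether formation) should give the vinylogous silyl ester, which tells the two carbonyl groups apart and stores the later enol nucleophile.

Step 2
Reactants: 2 3-[(tert-butyldimethylsilyl)oxy]-2-methylcyclohex-2-en-1-one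
Product: 3 (S)-3-[(tert-butyldimethylsilyl)oxy]-2-methylcyclohex-2-en-1-ol
Conditions: (R)-2-methyl-CBS-oxazaborolidine [(R)-1-methyl-3,3-diphenyltetrahydro-1H,3H-pyrrolo[1,2-c][1,3,2]oxazaborole] (0.1 equiv), BH3·SMe2, THF, −20 °C; MeOH, pH 7 buffer
Reagents that add atoms: none
Why: Corey–Bakshi–Shibata reduction should deliver hydride to one face of the ketone flanked by the substituted alkene (large) and CH2 (small), setting the (S)-carbinol that becomes the oxygen-bearing ring-fusion carbon, while 1,2-reduction leaves the silyl enol ether in place.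

Step 3
Reactants: 3 (S)-3-[(tert-butyldimethylsilyl)oxy]-2-methylcyclohex-2-en-1-ol
Product: 4 (S)-1-[(tert-butyldimethylsilyl)oxy]-2-methyl-3-[(triethylsilyl)oxy]cyclohex-1-ene
Conditions: TESCl, imidazole, DMF, 0 °C
Reagents that add atoms: triethylsilyl chloride, CC[Si](CC)(CC)Cl
Why: silylation of the secondary alcohol under basic conditions protects the acid-labile allylic alcohol and installs the latent oxygen nucleophile.

Step 4
Reactants: 5 3-methoxyprop-1-yne; 6 2-bromopropene
Product: 7 5-methoxy-2-methylpent-1-en-3-yne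
Conditions: Pd(PPh3)2Cl2 (cat.), CuI (cat.), Et3N, rt
Reagents that add atoms: none
Why: Sonogashira coupling of a terminal alkyne with a vinyl bromide should give the enyne, whose isopropenyl group is a latent tertiary propargylic cation.

Step 5
Reactants: 7 5-methoxy-2-methylpent-1-en-3-yne
Product: 8 Co2(CO)6 complex of 7
Conditions: Co2(CO)8, CH2Cl2, rt
Reagents that add atoms: dicobalt octacarbonyl, O=C=[Co](=C=O)(=C=O)(=C=O)[Co](=C=O)(=C=O)(=C=O)=C=O
Why: the alkyne displaces two CO ligands of Co2(CO)8 at room temperature to give the alkyne–hexacarbonyldicobalt complex, the alkene not being touched.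

Step 6
Reactants: 4 (S)-1-[(tert-butyldimethylsilyl)oxy]-2-methyl-3-[(triethylsilyl)oxy]cyclohex-1-ene; 8 Co2(CO)6 complex of 7
Product: 10 Co2(CO)6 complex of (5aR,9aS)-2,2,5a-trimethyl-3,4-didehydro-5,5a,7,8,9,9a-hexahydro-1-benzoxepin-6(2H)-one, via open-chain alkylated enyne complex 9 (not isolated)
Conditions: BF3·OEt2, CH2Cl2, −78 °C; then HBF4·OEt2, −78 to −20 °C; aq. NaHCO3
Reagents that add atoms: none
Why: BF3 ionises the propargylic methyl ether of 8 to the Co2(CO)6-stabilised primary propargylic cation, which silyl enol ether 4 captures at its methyl-bearing carbon (Nicholas reaction) to give ketone 9 with the new quaternary centre; HBF4 then protonates the isopropenyl group of the complexed enyne to the tertiary propargylic cation, and the neighbouring silyl ether oxygen closes on it with loss of the triethylsilyl group. The closest known reaction types are the Nicholas alkylation of silyl enol ethers, intramolecular Nicholas etherification to medium-ring ethers, and the double-Nicholas (4+3) annulation that gives Co2(CO)6-complexed cycloheptynes. The oxepane closes by attack of oxygen on the tertiary cationic carbon, the complexed triple bond lying inside the new seven-membered ring, which is possible because complexation bends the alkyne to about 140°. The quaternary carbon is controlled by the silyloxy-bearing stereocentre of 4: allylic 1,2-strain with the vinylic methyl group holds the OSiEt3 group pseudoaxial and the cation enters anti to it, so the new C–CH2 bond is trans to oxygen and the ring fusion becomes trans once both groups turn equatorial for closure. The step needs site selectivity (carbon to the CH2 terminus, oxygen to the C(CH3)2 terminus), and this is secured by timing, because under aprotic BF3 only the methyl ether can ionise and the tertiary cation appears only after the enol ether is consumed and acid is added.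

Step 7
Reactants: 10 Co2(CO)6 complex of (5aR,9aS)-2,2,5a-trimethyl-3,4-didehydro-5,5a,7,8,9,9a-hexahydro-1-benzoxepin-6(2H)-one
Product: 11 (5aR,9aS)-2,2,5a-trimethyl-5,5a,7,8,9,9a-hexahydro-1-benzoxepin-6(2H)-one
Conditions: Bu3SnH, toluene, 65 °C
Reagents that add atoms: none
Why: reductive decomplexation of alkyne–Co2(CO)6 complexes with tin hydride gives cis-alkenes, the only geometry possible in the seven-membered ring, and should leave the ketone untouched.

Step 8
Reactants: 11 (5aR,9aS)-2,2,5a-trimethyl-5,5a,7,8,9,9a-hexahydro-1-benzoxepin-6(2H)-one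
Product: 12 (3S,4S,5aR,9aS)-3,4-epoxy-2,2,5a-trimethyloctahydro-1-benzoxepin-6(2H)-one
Conditions: dimethyldioxirane, acetone, 0 °C
Reagents that add atoms: dimethyldioxirane, CC1(C)OO1
Why: neutral dioxirane epoxidation of the cis-alkene avoids Baeyer–Villiger oxidation of the ketone and should occur on the face opposite the axial 5a-methyl group, which later defines the oxepane carbinol configuration.

Step 9
Reactants: 12 (3S,4S,5aR,9aS)-3,4-epoxy-2,2,5a-trimethyloctahydro-1-benzoxepin-6(2H)-one
Product: 13 (3S,4S,5aS,9aS)-3,4-epoxy-2,2,5a-trimethyl-6-methylidenedecahydro-1-benzoxepine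
Conditions: MePPh3Br, KOtBu, toluene, 80 °C
Reagents that add atoms: methyltriphenylphosphonium bromide, C[P+](c1ccccc1)(c1ccccc1)c1ccccc1.[Br-]
Why: Wittig methylenation works on hindered α-quaternary cyclohexanones at raised temperature and tolerates the epoxide; the new CH2 is the future linker carbon.

Step 10
Reactants: 13 (3S,4S,5aS,9aS)-3,4-epoxy-2,2,5a-trimethyl-6-methylidenedecahydro-1-benzoxepine
Product: 14 (3S,5aS,9aS)-2,2,5a-trimethyl-6-methylidenedecahydro-1-benzoxepin-3-ol
Conditions: LiEt3BH, THF, 0 °C to rt; H2O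
Reagents that add atoms: none
Why: hydride opens the epoxide by SN2 attack at C-4, the carbon remote from the neopentyl C(CH3)2 centre, so oxygen stays on C-3 with the (S) configuration fixed by the epoxide face.

Step 11
Reactants: 14 (3S,5aS,9aS)-2,2,5a-trimethyl-6-methylidenedecahydro-1-benzoxepin-3-ol
Product: 15 tert-butyldimethylsilyl ether of 14
Conditions: TBSOTf, 2,6-lutidine, CH2Cl2, 0 °C
Reagents that add atoms: tert-butyldimethylsilyl triflate, CC(C)(C)[Si](C)(C)OS(=O)(=O)C(F)(F)F
Why: silylation with the silyl triflate protects the hindered secondary alcohol for the oxidations that follow.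

Step 12
Reactants: 15 tert-butyldimethylsilyl ether of 14
Product: 16 (3S,5aS,9aS)-3-[(tert-butyldimethylsilyl)oxy]-2,2,5a-trimethyl-6-methylidenedecahydro-1-benzoxepin-7-ol (C-7 epimers)
Conditions: SeO2 (0.5 equiv), tBuOOH, CH2Cl2, rt
Reagents that add atoms: tert-butyl hydroperoxide, CC(C)(C)OO (terminal oxidant; the oxygen atom is passed on by selenium dioxide, O=[Se]=O)
Why: Riley allylic oxidation (ene reaction, then 2,3-sigmatropic shift) returns the double bond to the exocyclic position and can only reach C-7, the single allylic carbon that bears hydrogen.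

Step 13
Reactants: 16 (3S,5aS,9aS)-3-[(tert-butyldimethylsilyl)oxy]-2,2,5a-trimethyl-6-methylidenedecahydro-1-benzoxepin-7-ol
Product: 17 (3S,5aS,9aS)-3-[(tert-butyldimethylsilyl)oxy]-2,2,5a-trimethyl-6-methylideneoctahydro-1-benzoxepin-7(2H)-one
Conditions: Dess–Martin periodinane, NaHCO3, CH2Cl2, 0 °C
Reagents that add atoms: none
Why: Dess–Martin oxidation of the allylic alcohol should give the α-methylene ketone under buffered, non-basic conditions.

Step 14
Reactants: 13 (3S,4S,5aS,9aS)-3,4-epoxy-2,2,5a-trimethyl-6-methylidenedecahydro-1-benzoxepine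
Product: 18 (3S,4S,5aS,9aS)-3,4-epoxy-2,2,5a-trimethyl-6-methylidenedecahydro-1-benzoxepin-7-ol (C-7 epimers)
Conditions: SeO2 (0.5 equiv), tBuOOH, CH2Cl2, rt
Reagents that add atoms: tert-butyl hydroperoxide, CC(C)(C)OO (terminal oxidant; the oxygen atom is passed on by selenium dioxide, O=[Se]=O)
Why: the same Riley allylic oxidation, again limited to C-7, with the epoxide expected to survive the near-neutral conditions.

Step 15
Reactants: 18 (3S,4S,5aS,9aS)-3,4-epoxy-2,2,5a-trimethyl-6-methylidenedecahydro-1-benzoxepin-7-ol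
Product: 19 (3S,4S,5aS,9aS)-3,4-epoxy-2,2,5a-trimethyl-6-methylideneoctahydro-1-benzoxepin-7(2H)-one
Conditions: Dess–Martin periodinane, NaHCO3, CH2Cl2, 0 °C
Reagents that add atoms: none
Why: Dess–Martin oxidation of the allylic alcohol to the α-methylene ketone.

Step 16
Reactants: 19 (3S,4S,5aS,9aS)-3,4-epoxy-2,2,5a-trimethyl-6-methylideneoctahydro-1-benzoxepin-7(2H)-one
Product: 20 (3S,4S,5aS,7R,9aS)-3,4-epoxy-2,2,5a,7-tetramethyl-6-methylidenedecahydro-1-benzoxepin-7-ol
Conditions: MeLi, THF, −78 °C
Reagents that add atoms: methyllithium, [Li]C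
Why: 1,2-addition of the organolithium to the enone carbonyl should come from the equatorial direction, away from the syn-axial 5a-methyl group, placing the new hydroxyl axial (7R) as in the target.

Step 17
Reactants: 20 (3S,4S,5aS,7R,9aS)-3,4-epoxy-2,2,5a,7-tetramethyl-6-methylidenedecahydro-1-benzoxepin-7-ol
Product: 21 (3S,5aS,7R,9aS)-2,2,5a,7-tetramethyl-6-methylidenedecahydro-1-benzoxepine-3,7-diol
Conditions: LiEt3BH, THF, rt; H2O
Reagents that add atoms: none
Why: as in step 10, hydride opens the epoxide at C-4, away from the neopentyl centre, now with no ketone present.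

Step 18
Reactants: 21 (3S,5aS,7R,9aS)-2,2,5a,7-tetramethyl-6-methylidenedecahydro-1-benzoxepine-3,7-diol
Product: 22 (3S,5aS,6S,7R,9aS)-6-(iodomethyl)-2,2,5a,7-tetramethyldecahydro-1-benzoxepine-3,7-diol
Conditions: 9-BBN (excess), THF, 60 °C; then NaOMe, I2, MeOH, 0 °C
Reagents that add atoms: iodine, II
Why: hydroboration puts boron on the terminal carbon and hydrogen on C-6 from the face opposite the axial 5a-methyl and 7-oxygen groups (setting C-6), and base-promoted iodinolysis of the B-alkyl bond gives the primary iodide (hydroboration–iodination).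

Step 19
Reactants: 22 (3S,5aS,6S,7R,9aS)-6-(iodomethyl)-2,2,5a,7-tetramethyldecahydro-1-benzoxepine-3,7-diol; 17 (3S,5aS,9aS)-3-[(tert-butyldimethylsilyl)oxy]-2,2,5a-trimethyl-6-methylideneoctahydro-1-benzoxepin-7(2H)-one
Product: 23 keto diol in which the CH2–CH2 link joins C-6 of the left 7-oxo-3-silyloxy half (6S) to C-6 of the right 3,7-diol half
Conditions: (Me3Si)3SiH, AIBN, toluene, 80 °C, slow addition
Reagents that add atoms: none
Why: Giese reaction: the primary radical from 22 adds to the unhindered CH2 terminus of the α-methylene ketone, and the α-keto radical takes hydrogen from the silane on the face opposite the axial methyl group, giving the equatorial side chain, which is also the thermodynamically preferred (epimerisable) isomer.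

Step 20
Reactants: 23 keto diol
Product: 24 left-half 7-methylidene compound (right-half 3,7-diol and left-half silyl ether unchanged)
Conditions: MePPh3Br, KOtBu (excess), THF, 0 °C to rt
Reagents that add atoms: methyltriphenylphosphonium bromide, C[P+](c1ccccc1)(c1ccccc1)c1ccccc1.[Br-]
Why: Wittig methylenation of the cyclohexanone; excess ylide makes up for the free hydroxyls, and any epimerisation at the α-carbon leads to the same equatorial isomer.

Step 21
Reactants: 24 left-half 7-methylidene compound
Product: 25 tert-butyldimethylsilyl ether of the target at the left-half carbinol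
Conditions: Dess–Martin periodinane, NaHCO3, CH2Cl2, rt
Reagents that add atoms: none
Why: Dess–Martin oxidation of the only free secondary alcohol gives the oxepan-3-one; the tertiary alcohol, the alkene and the silyl ether are inert.

Step 22
Reactants: 25 tert-butyldimethylsilyl ether of the target
Product: 26 target compound
Conditions: TBAF, THF, 50 °C
Reagents that add atoms: none
Why: fluoride cleavage of the silyl ether frees the left-half carbinol without touching the ketone, the alkene or the tertiary alcohol.

**Compound list**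

1 | 2-methylcyclohexane-1,3-dione | CC1C(=O)CCCC1=O | starting material
2 | 3-[(tert-butyldimethylsilyl)oxy]-2-methylcyclohex-2-en-1-one | CC1=C(O[Si](C)(C)C(C)(C)C)CCCC1=O | intermediate
3 | (S)-3-[(tert-butyldimethylsilyl)oxy]-2-methylcyclohex-2-en-1-ol | CC1=C(O[Si](C)(C)C(C)(C)C)CCC[C@@H]1O | intermediate
4 | (S)-1-[(tert-butyldimethylsilyl)oxy]-2-methyl-3-[(triethylsilyl)oxy]cyclohex-1-ene | CC1=C(O[Si](C)(C)C(C)(C)C)CCC[C@@H]1O[Si](CC)(CC)CC | intermediate
5 | 3-methoxyprop-1-yne | COCC#C | starting material
6 | 2-bromopropene | CC(Br)=C | starting material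
7 | 5-methoxy-2-methylpent-1-en-3-yne | COCC#CC(C)=C | intermediate
8 | Co2(CO)6 complex of 7 (dicobalt hexacarbonyl unit bridging the triple bond) | COCC12C3(C(C)=C)[Co]1(=C=O)(=C=O)(=C=O)[Co]23(=C=O)(=C=O)=C=O | intermediate
9 | Co2(CO)6 complex (at the triple bond) of (2R,3S)-2-methyl-2-(4-methylpent-4-en-2-yn-1-yl)-3-[(triethylsilyl)oxy]cyclohexan-1-one, side chain trans to the silyloxy group | O=C1[C@](C)(CC23C4(C(C)=C)[Co]2(=C=O)(=C=O)(=C=O)[Co]34(=C=O)(=C=O)=C=O)[C@@H](O[Si](CC)(CC)CC)CCC1 | intermediate (not isolated)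
10 | Co2(CO)6 complex (at C3≡C4) of (5aR,9aS)-2,2,5a-trimethyl-3,4-didehydro-5,5a,7,8,9,9a-hexahydro-1-benzoxepin-6(2H)-one, trans ring fusion | O=C1[C@]2(C)CC34C5(C(C)(C)O[C@H]2CCC1)[Co]3(=C=O)(=C=O)(=C=O)[Co]45(=C=O)(=C=O)=C=O | intermediate
11 | (5aR,9aS)-2,2,5a-trimethyl-5,5a,7,8,9,9a-hexahydro-1-benzoxepin-6(2H)-one (cis C3=C4) | O=C1[C@]2(C)C/C=C\C(C)(C)O[C@H]2CCC1 | intermediate
12 | (3S,4S,5aR,9aS)-3,4-epoxy-2,2,5a-trimethyloctahydro-1-benzoxepin-6(2H)-one (epoxide anti to the 5a-methyl group) | O=C1[C@]2(C)C[C@@H]3O[C@@H]3C(C)(C)O[C@H]2CCC1 | intermediate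
13 | (3S,4S,5aS,9aS)-3,4-epoxy-2,2,5a-trimethyl-6-methylidenedecahydro-1-benzoxepine | C=C1[C@]2(C)C[C@@H]3O[C@@H]3C(C)(C)O[C@H]2CCC1 | intermediate
14 | (3S,5aS,9aS)-2,2,5a-trimethyl-6-methylidenedecahydro-1-benzoxepin-3-ol | C=C1[C@]2(C)CC[C@H](O)C(C)(C)O[C@H]2CCC1 | intermediate
15 | tert-butyldimethylsilyl ether of 14 | C=C1[C@]2(C)CC[C@H](O[Si](C)(C)C(C)(C)C)C(C)(C)O[C@H]2CCC1 | intermediate
16 | (3S,5aS,9aS)-3-[(tert-butyldimethylsilyl)oxy]-2,2,5a-trimethyl-6-methylidenedecahydro-1-benzoxepin-7-ol (C-7 epimers) | C=C1[C@]2(C)CC[C@H](O[Si](C)(C)C(C)(C)C)C(C)(C)O[C@H]2CCC1O | intermediate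
17 | (3S,5aS,9aS)-3-[(tert-butyldimethylsilyl)oxy]-2,2,5a-trimethyl-6-methylideneoctahydro-1-benzoxepin-7(2H)-one | C=C1[C@]2(C)CC[C@H](O[Si](C)(C)C(C)(C)C)C(C)(C)O[C@H]2CCC1=O | intermediate
18 | (3S,4S,5aS,9aS)-3,4-epoxy-2,2,5a-trimethyl-6-methylidenedecahydro-1-benzoxepin-7-ol (C-7 epimers) | C=C1[C@]2(C)C[C@@H]3O[C@@H]3C(C)(C)O[C@H]2CCC1O | intermediate
19 | (3S,4S,5aS,9aS)-3,4-epoxy-2,2,5a-trimethyl-6-methylideneoctahydro-1-benzoxepin-7(2H)-one | C=C1[C@]2(C)C[C@@H]3O[C@@H]3C(C)(C)O[C@H]2CCC1=O | intermediate
20 | (3S,4S,5aS,7R,9aS)-3,4-epoxy-2,2,5a,7-tetramethyl-6-methylidenedecahydro-1-benzoxepin-7-ol | C=C1[C@]2(C)C[C@@H]3O[C@@H]3C(C)(C)O[C@H]2CC[C@@]1(C)O | intermediate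
21 | (3S,5aS,7R,9aS)-2,2,5a,7-tetramethyl-6-methylidenedecahydro-1-benzoxepine-3,7-diol | C=C1[C@]2(C)CC[C@H](O)C(C)(C)O[C@H]2CC[C@@]1(C)O | intermediate
22 | (3S,5aS,6S,7R,9aS)-6-(iodomethyl)-2,2,5a,7-tetramethyldecahydro-1-benzoxepine-3,7-diol | IC[C@H]1[C@]2(C)CC[C@H](O)C(C)(C)O[C@H]2CC[C@@]1(C)O | intermediate
23 | (3S,5aS,6S,9aS)-3-[(tert-butyldimethylsilyl)oxy]-6-{2-[(3S,5aS,6S,7R,9aS)-3,7-dihydroxy-2,2,5a,7-tetramethyldecahydro-1-benzoxepin-6-yl]ethyl}-2,2,5a-trimethyloctahydro-1-benzoxepin-7(2H)-one | O=C1CC[C@@H]2OC(C)(C)[C@@H](O[Si](C)(C)C(C)(C)C)CC[C@@]2(C)[C@@H]1CC[C@H]1[C@]2(C)CC[C@H](O)C(C)(C)O[C@H]2CC[C@@]1(C)O | intermediate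
24 | 7-methylidene analogue of 23 (left half 3S,5aS,6R,9aS with OTBS; right half 3S,5aS,6S,7R,9aS 3,7-diol) | C=C1CC[C@@H]2OC(C)(C)[C@@H](O[Si](C)(C)C(C)(C)C)CC[C@@]2(C)[C@@H]1CC[C@H]1[C@]2(C)CC[C@H](O)C(C)(C)O[C@H]2CC[C@@]1(C)O | intermediate
25 | tert-butyldimethylsilyl ether of the target at the left-half oxepane carbinol (right-half oxepan-3-one in place) | C=C1CC[C@@H]2OC(C)(C)[C@@H](O[Si](C)(C)C(C)(C)C)CC[C@@]2(C)[C@@H]1CC[C@H]1[C@]2(C)CCC(=O)C(C)(C)O[C@H]2CC[C@@]1(C)O | intermediate
26 | target CNP0160418.1 | C=C1CC[C@@H]2OC(C)(C)[C@@H](O)CC[C@@]2(C)[C@@H]1CC[C@H]1[C@]2(C)CCC(=O)C(C)(C)O[C@H]2CC[C@@]1(C)O | target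

**Totals**

Total step count: 22.
Longest linear sequence: 16 steps (steps 1–3, 6–9, 14–22).

**Steps most likely to fail, with fallbacks**

Step 6 (tandem Nicholas annulation). What may go wrong: Lewis-acid ionisation of the allylic silyloxy group of 4 before the carbon–carbon bond forms, with collapse to a cyclohexenone; and reversible re-ionisation of the tertiary propargylic ether with elimination back to the enyne. The fallback sets out from 4 and comes back at 11, closing the oxepene by ring-closing metathesis instead of cation capture. Silyl enol ether 4 is allylated under neutral conditions with allyl methyl carbonate and Pd2(dba)3/dppe in THF (Tsuji–Trost allylation, again anti to the silyloxy group) to give (2R,3S)-2-allyl-2-methyl-3-[(triethylsilyl)oxy]cyclohexan-1-one F1. HF·pyridine frees (2R,3S)-2-allyl-3-hydroxy-2-methylcyclohexan-1-one F2. Acid-catalysed alkylation with 2-methylbut-3-en-2-yl trichloroacetimidate (TfOH cat.) gives the tertiary allyl ether (2R,3S)-2-allyl-2-methyl-3-[(2-methylbut-3-en-2-yl)oxy]cyclohexan-1-one F3. The second-generation Grubbs catalyst in CH2Cl2 at 40 °C then closes the seven-membered ring to 11.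

Step 2 (asymmetric reduction). What may go wrong: slow hydride transfer to the electron-rich vinylogous ester carbonyl, erosion of enantioselectivity by uncatalysed borane reduction, and acid-triggered loss of water from the product on work-up. The fallback sets out from 2 and comes back at 3, using resolution in place of asymmetric catalysis. i-Bu2AlH in toluene at −78 °C with a basic work-up gives racemic 3-[(tert-butyldimethylsilyl)oxy]-2-methylcyclohex-2-en-1-ol F4. A lipase (Burkholderia cepacia, Amano PS) with vinyl acetate should acylate the (R)-enantiomer to (R)-3-[(tert-butyldimethylsilyl)oxy]-2-methylcyclohex-2-en-1-yl acetate F5, leaving 3, which is separated on base-washed silica.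

Step 8 (epoxidation). What may go wrong: poor facial selectivity on the flexible oxepene, which would blur the configuration of the left-half carbinol. The fallback sets out from 13 as obtained (mixed with its epoxide-face isomer) and comes back at 14, replacing substrate control by reagent control. Hydride opening as in step 10 gives 14 together with its 3-epimer (3R,5aS,9aS)-2,2,5a-trimethyl-6-methylidenedecahydro-1-benzoxepin-3-ol F6. Dess–Martin oxidation converges both on (5aS,9aS)-2,2,5a-trimethyl-6-methylideneoctahydro-1-benzoxepin-3(2H)-one F7. Reduction with (R)-2-methyl-CBS-oxazaborolidine and catecholborane, which does not hydroborate the exocyclic alkene, should return the (S)-carbinol 14, since the ketone is flanked by a quaternary carbon and a CH2 group. For the right half the epoxide face is of no consequence, because that carbinol is oxidised in step 21.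

Further compounds
F1 | step 6 | (2R,3S)-2-allyl-2-methyl-3-[(triethylsilyl)oxy]cyclohexan-1-one | O=C1[C@](C)(CC=C)[C@@H](O[Si](CC)(CC)CC)CCC1
F2 | step 6 | (2R,3S)-2-allyl-3-hydroxy-2-methylcyclohexan-1-one | O=C1[C@](C)(CC=C)[C@@H](O)CCC1
F3 | step 6 | (2R,3S)-2-allyl-2-methyl-3-[(2-methylbut-3-en-2-yl)oxy]cyclohexan-1-one | O=C1[C@](C)(CC=C)[C@@H](OC(C)(C)C=C)CCC1
F4 | step 2 | racemic 3-[(tert-butyldimethylsilyl)oxy]-2-methylcyclohex-2-en-1-ol | CC1=C(O[Si](C)(C)C(C)(C)C)CCCC1O
F5 | step 2 | (R)-3-[(tert-butyldimethylsilyl)oxy]-2-methylcyclohex-2-en-1-yl acetate | CC1=C(O[Si](C)(C)C(C)(C)C)CCC[C@H]1OC(C)=O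
F6 | step 8 | (3R,5aS,9aS)-2,2,5a-trimethyl-6-methylidenedecahydro-1-benzoxepin-3-ol | C=C1[C@]2(C)CC[C@@H](O)C(C)(C)O[C@H]2CCC1
F7 | step 8 | (5aS,9aS)-2,2,5a-trimethyl-6-methylideneoctahydro-1-benzoxepin-3(2H)-one | C=C1[C@]2(C)CCC(=O)C(C)(C)O[C@H]2CCC1
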